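**Retrosynthetic overview**

1. Rings are lettered A to G from the 2,4,6-trihydroxyphenyl end; in each ring C1 is the carbon bound to the ether oxygen that leads back towards ring A (in ring A, C1 carries the oxygen to ring B). The strategy rests on the hydroxyls at A-C4, C-C4, D-C4, E-C3 and G-C4, each para to an aryl ether carbon (A-C1, C-C1, D-C1, E-C6, G-C1; D-C4 is also ortho to D-C5). Each travels as CHO, which first activates fluoride displacement at those ether carbons and is then converted into OH.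
2. Target ⇐ BBr3 cleavage of thirteen methyl ethers ⇐ five-fold Baeyer–Villiger oxidation of a heptaaryl pentaaldehyde (five aryl C–O bonds made).
3. Pentaaldehyde ⇐ SNAr union at the fluorine ortho to the formyl group of ring D: tetramer ABCD–F plus trimer phenol HO–EFG.
4. Both halves ⇐ SNAr of fluorobenzaldehydes (rings A, C, D, E, G) with 2,6-dimethoxyhydroquinone (rings B, F); the oxygens of rings C and E that face ring D are carried as bromides and unmasked by borylation–oxidation.
5. No ring is formed: all seven benzene rings are bought. Linking order: A–B, B–C, C–D and, in parallel, E–F, F–G; then D–E.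

Key step: step 14

Assumption: 3-fluoro-2-methoxyphenol and the three fluorinated benzaldehydes are treated as purchasable, and all hydroquinone-type and polyphenolic intermediates are handled under argon in degassed solvents.

**Route**

Step 1
Reactants: 1 2,6-dimethoxy-1,4-benzoquinone
Product: 2 2,6-dimethoxybenzene-1,4-diol (2,6-dimethoxyhydroquinone)
Conditions: Na2S2O4, THF/H2O, rt, argon
Reagents that add atoms: none
Why: Dithionite reduction of a quinone to its hydroquinone is a clean two-electron reduction, and the air-sensitive product is used directly.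

Step 2
Reactants: 2 2,6-dimethoxybenzene-1,4-diol (3 equiv), 3 4-fluoro-3,5-dimethoxybenzaldehyde
Product: 4 4-(4-hydroxy-3,5-dimethoxyphenoxy)-3,5-dimethoxybenzaldehyde (AB phenol)
Conditions: Cs2CO3, degassed DMSO, 110 °C, argon
Reagents that add atoms: none
Why: Nucleophilic aromatic substitution (SNAr) para to the formyl group, in which the fluoride flanked by two methoxy groups can only be reached by the unhindered and slightly more acidic 4-hydroxyl of 2, since the 1-hydroxyl would have to form a tetra-ortho-substituted diaryl ether.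

Step 3
Reactants: 5 4-fluoro-2,6-dimethoxybenzaldehyde
Product: 6 3-bromo-4-fluoro-2,6-dimethoxybenzaldehyde
Conditions: NBS (1.05 equiv), MeCN, 0 °C to rt
Reagents that add atoms: N-bromosuccinimide, O=C1CCC(=O)N1Br
Why: Electrophilic aromatic bromination goes to C3 (equivalent to C5), which is ortho to one methoxy group, para to the other and meta to the formyl group, and one equivalent of NBS should stop at the monobromide.

Step 4
Reactants: 4 AB phenol, 6 3-bromo-4-fluoro-2,6-dimethoxybenzaldehyde
Product: 7 3-bromo-4-[4-(4-formyl-2,6-dimethoxyphenoxy)-2,6-dimethoxyphenoxy]-2,6-dimethoxybenzaldehyde (ABC bromide)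
Conditions: Cs2CO3, DMSO, 90 °C
Reagents that add atoms: none
Why: SNAr of the 2,6-dimethoxyphenoxide of 4 at the only fluoride present, which is para to the formyl group and further activated inductively by the ortho bromine, while the bromine itself is meta to the formyl group and survives as the masked ring C oxygen.

Step 5
Reactants: 7 ABC bromide
Product: 9 4-[4-(4-formyl-2,6-dimethoxyphenoxy)-2,6-dimethoxyphenoxy]-3-hydroxy-2,6-dimethoxybenzaldehyde (ABC phenol), via pinacol boronate 8 (not isolated)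
Conditions: B2pin2, Pd(OAc)2 (5 mol %), SPhos (2-dicyclohexylphosphino-2',6'-dimethoxybiphenyl), KOAc, 1,4-dioxane, 100 °C; then NaBO3·4H2O, THF/H2O, rt
Reagents that add atoms: bis(pinacolato)diboron, CC1(C)OB(OC1(C)C)B1OC(C)(C)C(C)(C)O1 (boron and pinacolate of intermediate 8); sodium perborate, [Na+].[O-]OB=O (oxygen of the new hydroxyl)
Why: Miyaura borylation under KOAc tolerates the aldehydes and, with a bulky biarylphosphine, the di-ortho-substituted bromide, and the perborate oxidation of the C–B bond that follows is much faster than any Dakin oxidation of the methoxybenzaldehydes.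

Step 6
Reactants: 9 ABC phenol, 10 2,4-difluoro-6-methoxybenzaldehyde (1.3 equiv)
Product: 11 4-[4-(4-formyl-2,6-dimethoxyphenoxy)-2,6-dimethoxyphenoxy]-3-(3-fluoro-4-formyl-5-methoxyphenoxy)-2,6-dimethoxybenzaldehyde (ABCD fluoride)
Conditions: K2CO3, DMF, rt to 45 °C
Reagents that add atoms: none
Why: SNAr at the 4-fluorine of 10, which is para to the formyl group and unhindered and is therefore preferred by the bulky phenoxide of 9 over the 2-fluorine beside the formyl group; excess 10 and mild temperature should keep the second fluoride for step 13.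

Step 7
Reactants: 12 3-fluoro-2-methoxyphenol
Product: 13 4-fluoro-2-hydroxy-3-methoxybenzaldehyde
Conditions: MgCl2, Et3N, paraformaldehyde, MeCN, reflux
Reagents that add atoms: paraformaldehyde (as formaldehyde), C=O
Why: Magnesium-mediated ortho-formylation of a phenol (Casnati–Skattebøl) formylates only ortho to the hydroxyl, and the single free ortho position is the carbon para to fluorine.

Step 8
Reactants: 13 4-fluoro-2-hydroxy-3-methoxybenzaldehyde
Product: 14 5-bromo-4-fluoro-2-hydroxy-3-methoxybenzaldehyde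
Conditions: NBS, MeCN, 0 °C to rt
Reagents that add atoms: N-bromosuccinimide, O=C1CCC(=O)N1Br
Why: Electrophilic bromination para to the free hydroxyl (as in the bromination of o-vanillin) places bromine at C5, which is also ortho to fluorine and meta to the formyl group.

Step 9
Reactants: 14 5-bromo-4-fluoro-2-hydroxy-3-methoxybenzaldehyde
Product: 15 5-bromo-4-fluoro-2,3-dimethoxybenzaldehyde
Conditions: MeI, K2CO3, acetone, reflux
Reagents that add atoms: iodomethane, CI
Why: Williamson O-methylation of the salicylaldehyde-type phenoxide, which is too weak a nucleophile to attack the aryl fluoride under these mild conditions.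

Step 10
Reactants: 15 5-bromo-4-fluoro-2,3-dimethoxybenzaldehyde, 2 2,6-dimethoxybenzene-1,4-diol (3 equiv)
Product: 16 5-bromo-4-(4-hydroxy-3,5-dimethoxyphenoxy)-2,3-dimethoxybenzaldehyde (EF phenol)
Conditions: Cs2CO3, degassed DMSO, 80 °C, argon
Reagents that add atoms: none
Why: SNAr para to the formyl group at a fluoride flanked by bromine and methoxy, which again admits only the unhindered 4-hydroxyl of the hydroquinone and leaves the 2,6-dimethoxyphenol hydroxyl free for ring G.

Step 11
Reactants: 16 EF phenol, 5 4-fluoro-2,6-dimethoxybenzaldehyde (1.5 equiv)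
Product: 17 5-bromo-4-[4-(4-formyl-3,5-dimethoxyphenoxy)-3,5-dimethoxyphenoxy]-2,3-dimethoxybenzaldehyde (EFG bromide)
Conditions: Cs2CO3, DMSO, 110 °C
Reagents that add atoms: none
Why: SNAr of the hindered 2,6-dimethoxyphenoxide of 16 at the unhindered 4-fluoride of 5, para to its formyl group; 16 carries no fluoride, and its bromine is meta to a formyl group and inert.

Step 12
Reactants: 17 EFG bromide
Product: 19 4-[4-(4-formyl-3,5-dimethoxyphenoxy)-3,5-dimethoxyphenoxy]-5-hydroxy-2,3-dimethoxybenzaldehyde (EFG phenol), via pinacol boronate 18 (not isolated)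
Conditions: B2pin2, Pd(dppf)Cl2 (5 mol %), KOAc, 1,4-dioxane, 90 °C; then NaBO3·4H2O, THF/H2O, rt
Reagents that add atoms: bis(pinacolato)diboron, CC1(C)OB(OC1(C)C)B1OC(C)(C)C(C)(C)O1 (boron and pinacolate of intermediate 18); sodium perborate, [Na+].[O-]OB=O (oxygen of the new hydroxyl)
Why: Miyaura borylation of a bromide with only one ortho substituent followed by perborate oxidation of the C–B bond, with the new hydroxyl meta to the ring E formyl group and therefore not prone to Dakin cleavage.

Step 13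
Reactants: 11 ABCD fluoride, 19 EFG phenol (1.1 equiv)
Product: 20 heptaaryl hexaether pentaaldehyde (formyl on rings A, C, D, E, G; thirteen methoxy groups)
Conditions: Cs2CO3, DMSO, 90 °C
Reagents that add atoms: none
Why: SNAr at the fluorine ortho to the formyl group of ring D, the only aryl fluoride in either fragment, by a phenoxide that has a free ortho position on one side.

Step 14
Reactants: 20 heptaaryl pentaaldehyde
Product: 22 trideca-O-methyl pentaphenol of the target, via pentaformate 21 (not isolated)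
Conditions: mCPBA (about 6 equiv), CH2Cl2, 0 °C to rt; cold aqueous Na2S2O3/NaHCO3 wash; then K2CO3 (cat.), degassed MeOH, 0 °C, AcOH quench
Reagents that add atoms: meta-chloroperoxybenzoic acid, OOC(=O)c1cccc(Cl)c1
Why: Each formyl carbonyl adds the peracid to give a Criegee adduct, the ring carbon migrates from carbon to the peroxide oxygen as 3-chlorobenzoate leaves, and the five aryl formates of 21 are then opened by methanol, so that five aryl C–O bonds replace five aryl C–C bonds. The closest known reaction is the Baeyer–Villiger (Dakin-type) oxidation of polymethoxybenzaldehydes to phenols through their formates, here run on five formyl groups of one molecule. No ring closes and no stereocentre is formed. The step needs aryl migration to beat hydride migration at all five sites, which the substrate secures by an aryloxy donor para to every formyl carbon, reinforced by two ortho oxygens in rings C, D and G and by one ortho methoxy group in ring E. It also needs the aldehydes to react before the electron-rich rings B and F are hydroxylated, which rests on the faster carbonyl addition at 0 °C, on near-stoichiometric peracid, and on destroying all peracid before methanolysis frees the phenols.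

Step 15
Reactants: 22 trideca-O-methyl pentaphenol
Product: 23 CNP0130704.0 (target, eighteen free hydroxyls)
Conditions: BBr3 (large excess), CH2Cl2, −78 °C to rt; MeOH then H2O quench; reversed-phase purification under argon
Reagents that add atoms: none
Why: BBr3 ether cleavage removes the thirteen methyl groups by bromide attack on the boron-complexed O–CH3 carbons, whereas the six diaryl ether bonds offer no sp3 carbon and should persist.

**Compound list**

1 | 2,6-dimethoxy-1,4-benzoquinone | COC1=CC(=O)C=C(OC)C1=O | starting material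
2 | 2,6-dimethoxybenzene-1,4-diol (2,6-dimethoxyhydroquinone, rings B and F) | COc1cc(O)cc(OC)c1O | intermediate
3 | 4-fluoro-3,5-dimethoxybenzaldehyde (ring A) | COc1cc(C=O)cc(OC)c1F | starting material
4 | 4-(4-hydroxy-3,5-dimethoxyphenoxy)-3,5-dimethoxybenzaldehyde (AB phenol) | COc1cc(C=O)cc(OC)c1Oc1cc(OC)c(O)c(OC)c1 | intermediate
5 | 4-fluoro-2,6-dimethoxybenzaldehyde (rings C and G) | COc1cc(F)cc(OC)c1C=O | starting material
6 | 3-bromo-4-fluoro-2,6-dimethoxybenzaldehyde | COc1cc(F)c(Br)c(OC)c1C=O | intermediate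
7 | 3-bromo-4-[4-(4-formyl-2,6-dimethoxyphenoxy)-2,6-dimethoxyphenoxy]-2,6-dimethoxybenzaldehyde (ABC bromide) | O=Cc1cc(OC)c(Oc2cc(OC)c(Oc3cc(OC)c(C=O)c(OC)c3Br)c(OC)c2)c(OC)c1 | intermediate
8 | pinacol boronate of the ABC trimer (Bpin in place of Br of 7) | O=Cc1cc(OC)c(Oc2cc(OC)c(Oc3cc(OC)c(C=O)c(OC)c3B4OC(C)(C)C(C)(C)O4)c(OC)c2)c(OC)c1 | intermediate
9 | 4-[4-(4-formyl-2,6-dimethoxyphenoxy)-2,6-dimethoxyphenoxy]-3-hydroxy-2,6-dimethoxybenzaldehyde (ABC phenol) | O=Cc1cc(OC)c(Oc2cc(OC)c(Oc3cc(OC)c(C=O)c(OC)c3O)c(OC)c2)c(OC)c1 | intermediate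
10 | 2,4-difluoro-6-methoxybenzaldehyde (ring D) | COc1cc(F)cc(F)c1C=O | starting material
11 | 4-[4-(4-formyl-2,6-dimethoxyphenoxy)-2,6-dimethoxyphenoxy]-3-(3-fluoro-4-formyl-5-methoxyphenoxy)-2,6-dimethoxybenzaldehyde (ABCD fluoride) | O=Cc1cc(OC)c(Oc2cc(OC)c(Oc3cc(OC)c(C=O)c(OC)c3Oc3cc(OC)c(C=O)c(F)c3)c(OC)c2)c(OC)c1 | intermediate
12 | 3-fluoro-2-methoxyphenol | COc1c(O)cccc1F | starting material
13 | 4-fluoro-2-hydroxy-3-methoxybenzaldehyde | COc1c(F)ccc(C=O)c1O | intermediate
14 | 5-bromo-4-fluoro-2-hydroxy-3-methoxybenzaldehyde | COc1c(F)c(Br)cc(C=O)c1O | intermediate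
15 | 5-bromo-4-fluoro-2,3-dimethoxybenzaldehyde (ring E) | COc1c(F)c(Br)cc(C=O)c1OC | intermediate
16 | 5-bromo-4-(4-hydroxy-3,5-dimethoxyphenoxy)-2,3-dimethoxybenzaldehyde (EF phenol) | COc1c(Oc2cc(OC)c(O)c(OC)c2)c(Br)cc(C=O)c1OC | intermediate
17 | 5-bromo-4-[4-(4-formyl-3,5-dimethoxyphenoxy)-3,5-dimethoxyphenoxy]-2,3-dimethoxybenzaldehyde (EFG bromide) | COc1c(Oc2cc(OC)c(Oc3cc(OC)c(C=O)c(OC)c3)c(OC)c2)c(Br)cc(C=O)c1OC | intermediate
18 | pinacol boronate of the EFG trimer (Bpin in place of Br of 17) | COc1c(Oc2cc(OC)c(Oc3cc(OC)c(C=O)c(OC)c3)c(OC)c2)c(B4OC(C)(C)C(C)(C)O4)cc(C=O)c1OC | intermediate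
19 | 4-[4-(4-formyl-3,5-dimethoxyphenoxy)-3,5-dimethoxyphenoxy]-5-hydroxy-2,3-dimethoxybenzaldehyde (EFG phenol) | COc1c(Oc2cc(OC)c(Oc3cc(OC)c(C=O)c(OC)c3)c(OC)c2)c(O)cc(C=O)c1OC | intermediate
20 | heptaaryl hexaether pentaaldehyde (formyl on rings A, C, D, E, G; thirteen OMe) | O=Cc1cc(OC)c(Oc2cc(OC)c(Oc3cc(OC)c(C=O)c(OC)c3Oc3cc(OC)c(C=O)c(Oc4cc(C=O)c(OC)c(OC)c4Oc4cc(OC)c(Oc5cc(OC)c(C=O)c(OC)c5)c(OC)c4)c3)c(OC)c2)c(OC)c1 | intermediate
21 | pentaformate (OCHO in place of each CHO of 20) | O=COc1cc(OC)c(Oc2cc(OC)c(Oc3cc(OC)c(OC=O)c(OC)c3Oc3cc(OC)c(OC=O)c(Oc4cc(OC=O)c(OC)c(OC)c4Oc4cc(OC)c(Oc5cc(OC)c(OC=O)c(OC)c5)c(OC)c4)c3)c(OC)c2)c(OC)c1 | intermediate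
22 | trideca-O-methyl pentaphenol (OH on rings A, C, D, E, G in place of CHO) | Oc1cc(OC)c(Oc2cc(OC)c(Oc3cc(OC)c(O)c(OC)c3Oc3cc(OC)c(O)c(Oc4cc(O)c(OC)c(OC)c4Oc4cc(OC)c(Oc5cc(OC)c(O)c(OC)c5)c(OC)c4)c3)c(OC)c2)c(OC)c1 | intermediate
23 | CNP0130704.0 | Oc1cc(O)c(Oc2cc(O)c(Oc3cc(O)c(O)c(O)c3Oc3cc(O)c(O)c(Oc4cc(O)c(O)c(O)c4Oc4cc(O)c(Oc5cc(O)c(O)c(O)c5)c(O)c4)c3)c(O)c2)c(O)c1 | target

**Step count**

Total: 15 steps. Longest linear sequence: 9 steps (12 → 13 → 14 → 15 → 16 → 17 → 19 → 20 → 22 → 23). The ABCD branch (1 → 2 → 4 → 7 → 9 → 11) runs in parallel.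

**Steps most likely to fail**

Step 14 (five-fold oxidation). Conversion may stall before all five formyl groups have reacted. Hydride instead of aryl migration is most likely at ring A, where the para oxygen is twisted by two flanking methoxy groups and no ortho oxygen helps. Excess peracid may also hydroxylate the electron-rich rings B and F. Fallback: the oxidation is staged, setting out from 7 and returning at 23. The two aldehydes of 7 (rings A and C, whose activating role is over) are oxidised with mCPBA to the bis(formate) F1, and K2CO3 in methanol opens it to the bisphenol F2, where any ring A carboxylic acid is still easy to separate. MeI/K2CO3 caps both hydroxyls to give the bromide 2-bromo-1-[2,6-dimethoxy-4-(2,4,6-trimethoxyphenoxy)phenoxy]-3,4,5-trimethoxybenzene F3, which costs nothing because the last step cleaves every methyl ether. Borylation (B2pin2, Pd(OAc)2, SPhos, KOAc) gives the pinacol boronate F4, and perborate gives the phenol F5. SNAr with 10 (K2CO3, DMF) gives the tetraaryl fluoride F6, and SNAr with 19 (Cs2CO3, DMSO) gives the heptaaryl trialdehyde F7, which carries formyl groups only on rings D, E and G, the three best migrating rings. Three-fold mCPBA oxidation through the tris(formate) F8 and methanolysis give the pentadeca-O-methyl triphenol F9, and BBr3 converts it into 23.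

Step 2 (first hydroquinone arylation). Fluoride displacement at a carbon flanked by two methoxy donors may be sluggish, and at the temperature it needs the unprotected hydroquinone may be lost to oxidation by trace oxygen or to double arylation. Fallback: a protected single-phenol partner is used, setting out from 3 and returning at 4. Syringaldehyde F10 is protected with MOMCl/iPr2NEt as 3,5-dimethoxy-4-(methoxymethoxy)benzaldehyde F11. mCPBA gives the aryl formate F12, and K2CO3 in methanol gives 3,5-dimethoxy-4-(methoxymethoxy)phenol F13. Its single unhindered phenoxide tolerates forcing SNAr conditions with 3 (Cs2CO3, NMP, 140 °C) to give the MOM ether 4-[3,5-dimethoxy-4-(methoxymethoxy)phenoxy]-3,5-dimethoxybenzaldehyde F14, and HCl in methanol followed by aqueous work-up gives 4.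

Step 5 (borylation–oxidation of the ABC bromide). Oxidative addition at the bromide flanked by a methoxy and a bulky aryloxy group may be slow, so that protodebromination or protodeboronation outruns formation of the phenol. Fallback: the oxygen is installed on the monomer and protected, setting out from 6 and returning at 9. Bromide 6, flanked only by methoxy and fluorine, is borylated (B2pin2, Pd(dppf)Cl2, KOAc) to the pinacol boronate F15 and oxidised with perborate to 4-fluoro-3-hydroxy-2,6-dimethoxybenzaldehyde F16. MOMCl/iPr2NEt gives 4-fluoro-2,6-dimethoxy-3-(methoxymethoxy)benzaldehyde F17, whose fluoride is no longer deactivated by a phenoxide. SNAr with 4 (Cs2CO3, DMSO) gives the MOM-protected ABC trimer F18, and HCl in methanol gives 9.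

**Further compounds**

F1 | step 14 | bis(formate) of the ABC bromide | O=COc1cc(OC)c(Oc2cc(OC)c(Oc3cc(OC)c(OC=O)c(OC)c3Br)c(OC)c2)c(OC)c1
F2 | step 14 | ABC bromide bisphenol (OH in place of both CHO of 7) | Oc1cc(OC)c(Oc2cc(OC)c(Oc3cc(OC)c(O)c(OC)c3Br)c(OC)c2)c(OC)c1
F3 | step 14 | 2-bromo-1-[2,6-dimethoxy-4-(2,4,6-trimethoxyphenoxy)phenoxy]-3,4,5-trimethoxybenzene | COc1cc(OC)c(Oc2cc(OC)c(Oc3cc(OC)c(OC)c(OC)c3Br)c(OC)c2)c(OC)c1
F4 | step 14 | pinacol boronate from F3 | COc1cc(OC)c(Oc2cc(OC)c(Oc3cc(OC)c(OC)c(OC)c3B4OC(C)(C)C(C)(C)O4)c(OC)c2)c(OC)c1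
F5 | step 14 | 2-[2,6-dimethoxy-4-(2,4,6-trimethoxyphenoxy)phenoxy]-3,4,5-trimethoxyphenol | COc1cc(OC)c(Oc2cc(OC)c(Oc3cc(OC)c(OC)c(OC)c3O)c(OC)c2)c(OC)c1
F6 | step 14 | tetraaryl fluoride with formyl on ring D only | COc1cc(OC)c(Oc2cc(OC)c(Oc3cc(OC)c(OC)c(OC)c3Oc3cc(OC)c(C=O)c(F)c3)c(OC)c2)c(OC)c1
F7 | step 14 | heptaaryl trialdehyde (formyl on rings D, E, G; fifteen OMe) | COc1cc(OC)c(Oc2cc(OC)c(Oc3cc(OC)c(OC)c(OC)c3Oc3cc(OC)c(C=O)c(Oc4cc(C=O)c(OC)c(OC)c4Oc4cc(OC)c(Oc5cc(OC)c(C=O)c(OC)c5)c(OC)c4)c3)c(OC)c2)c(OC)c1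
F8 | step 14 | tris(formate) from F7 | COc1cc(OC)c(Oc2cc(OC)c(Oc3cc(OC)c(OC)c(OC)c3Oc3cc(OC)c(OC=O)c(Oc4cc(OC=O)c(OC)c(OC)c4Oc4cc(OC)c(Oc5cc(OC)c(OC=O)c(OC)c5)c(OC)c4)c3)c(OC)c2)c(OC)c1
F9 | step 14 | pentadeca-O-methyl triphenol (OH on rings D, E, G) | COc1cc(OC)c(Oc2cc(OC)c(Oc3cc(OC)c(OC)c(OC)c3Oc3cc(OC)c(O)c(Oc4cc(O)c(OC)c(OC)c4Oc4cc(OC)c(Oc5cc(OC)c(O)c(OC)c5)c(OC)c4)c3)c(OC)c2)c(OC)c1
F10 | step 2 | syringaldehyde (4-hydroxy-3,5-dimethoxybenzaldehyde, purchased) | COc1cc(C=O)cc(OC)c1O
F11 | step 2 | 3,5-dimethoxy-4-(methoxymethoxy)benzaldehyde | COCOc1c(OC)cc(C=O)cc1OC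
F12 | step 2 | 3,5-dimethoxy-4-(methoxymethoxy)phenyl formate | COCOc1c(OC)cc(OC=O)cc1OC
F13 | step 2 | 3,5-dimethoxy-4-(methoxymethoxy)phenol | COCOc1c(OC)cc(O)cc1OC
F14 | step 2 | 4-[3,5-dimethoxy-4-(methoxymethoxy)phenoxy]-3,5-dimethoxybenzaldehyde | COCOc1c(OC)cc(Oc2c(OC)cc(C=O)cc2OC)cc1OC
F15 | step 5 | 4-fluoro-2,6-dimethoxy-3-(4,4,5,5-tetramethyl-1,3,2-dioxaborolan-2-yl)benzaldehyde | COc1cc(F)c(B2OC(C)(C)C(C)(C)O2)c(OC)c1C=O
F16 | step 5 | 4-fluoro-3-hydroxy-2,6-dimethoxybenzaldehyde | COc1cc(F)c(O)c(OC)c1C=O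
F17 | step 5 | 4-fluoro-2,6-dimethoxy-3-(methoxymethoxy)benzaldehyde | COCOc1c(F)cc(OC)c(C=O)c1OC
F18 | step 5 | MOM ether of the ABC phenol 9 | O=Cc1cc(OC)c(Oc2cc(OC)c(Oc3cc(OC)c(C=O)c(OC)c3OCOC)c(OC)c2)c(OC)c1
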